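**Retrosynthetic overview**

1. Last bond, aryl–CH2: an arylcopper from 5-iodo-2,3-dimethoxy-6-methylphenol displaces the primary allylic bromide of the complete side chain (SN2, both E alkenes kept).
2. Key bond, lactone CH2–C(sp2): a light-driven nickel coupling joins the primary alcohol of the trans-methyl lactone (as a benzoxazolium adduct, radical route) to an (E)-alkenyl bromide.
3. The alkenyl bromide comes from geranyl acetate (one E alkene bought): ozonolysis, alkyne homologation, C-methylation, hydrozirconation/bromination (second E alkene).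
4. The lactone comes from the trityl ether of the L-glutamic acid lactone: trans-selective enolate methylation, then detritylation.
5. The arene comes from 2,3,4-trimethoxybenzaldehyde: ortho-lithiation/iodination, BCl3 demethylation, CHO to CH3. No ring is formed in the route; the benzene ring and the lactone ring are both bought.

Assumption: (5S)-5-[(trityloxy)methyl]dihydrofuran-2(3H)-one 1 is bought as such; if it is not, one tritylation of the commercial hydroxymethyl lactone is added.

**Route**

Step 1
Reactants: 1 (5S)-5-[(trityloxy)methyl]dihydrofuran-2(3H)-one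
Product: 3 (3R,5S)-3-methyl-5-[(trityloxy)methyl]dihydrofuran-2(3H)-one, via lithium enolate 2 (not isolated)
Conditions: LDA (1.05 equiv), THF, −78 °C; MeI, −78 → −40 °C
Reagents that add atoms: iodomethane, [CH3]I
Why: Kinetic enolate alkylation of a γ-substituted γ-butyrolactone, in which MeI attacks the face anti to the bulky CH2OTr group, so the bought C5 centre sets the new C3 centre trans (3R).

Step 2
Reactants: 3 (3R,5S)-3-methyl-5-[(trityloxy)methyl]dihydrofuran-2(3H)-one
Product: 4 (3R,5S)-5-(hydroxymethyl)-3-methyldihydrofuran-2(3H)-one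
Conditions: AcOH/H2O (4:1), 50 °C
Reagents that add atoms: none
Why: Acid-catalysed detritylation (SN1 at the trityl carbon) that leaves the lactone and both stereocentres untouched.

Step 3
Reactants: 5 geranyl acetate, (2E)-3,7-dimethylocta-2,6-dien-1-yl acetate
Product: 7 (2E)-3-methyl-6-oxohex-2-en-1-yl acetate, via secondary ozonide 6 (not isolated)
Conditions: O3 (1.0 equiv, Sudan Red end point), CH2Cl2, −78 °C; then Me2S, −78 °C → rt
Reagents that add atoms: ozone, [O-][O+]=O
Why: Ozonolysis (Criegee mechanism) with reductive work-up, selective because the 6,7-alkene is more electron-rich than the 2,3-alkene deactivated by the allylic acetate; the (2E) alkene is carried over from 5.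

Step 4
Reactants: 7 (2E)-3-methyl-6-oxohex-2-en-1-yl acetate
Product: 8 (2E)-3-methylhept-2-en-6-yn-1-ol
Conditions: dimethyl (1-diazo-2-oxopropyl)phosphonate, K2CO3, MeOH, 0 °C → rt
Reagents that add atoms: dimethyl (1-diazo-2-oxopropyl)phosphonate, COP(=O)(OC)C(=[N+]=[N-])C(C)=O
Why: Ohira–Bestmann form of the Seyferth–Gilbert homologation, in which the diazomethylphosphonate anion adds to the aldehyde and loss of phosphate and N2 with a 1,2-hydrogen shift gives the terminal alkyne, while K2CO3/MeOH removes the acetate in the same pot.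

Step 5
Reactants: 8 (2E)-3-methylhept-2-en-6-yn-1-ol
Product: 10 (2E)-3-methyloct-2-en-6-yn-1-ol, via lithium alkoxide acetylide 9 (not isolated)
Conditions: n-BuLi (2.1 equiv), THF, −78 → 0 °C; MeI (1.05 equiv), DMPU, −78 °C → rt; H2O
Reagents that add atoms: iodomethane, [CH3]I
Why: Alkylation of a lithium acetylide (SN2 on MeI), in which the dianion reacts at carbon because the lithium alkoxide is far less nucleophilic.

Step 6
Reactants: 10 (2E)-3-methyloct-2-en-6-yn-1-ol
Product: 13 (2E,6E)-7-bromo-3-methylocta-2,6-dien-1-ol, via alkenylzirconocene 11 (not isolated), via zirconium alkoxide 12 (not isolated)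
Conditions: Cp2Zr(H)Cl (2.5 equiv), THF, rt → 50 °C; NBS (1.1 equiv), 0 °C; dilute aq. HCl
Reagents that add atoms: N-bromosuccinimide, O=C1CCC(=O)N1Br
Why: Hydrozirconation then bromodezirconation, where syn addition of Zr–H with zirconium settling on the less hindered methyl-bearing carbon (reversible with excess hydride) and bromination with retention fix the (6E) alkenyl bromide.

Step 7
Reactants: 4 (3R,5S)-5-(hydroxymethyl)-3-methyldihydrofuran-2(3H)-one; 13 (2E,6E)-7-bromo-3-methylocta-2,6-dien-1-ol
Product: 15 (3R,5S)-5-[(2E,6E)-8-hydroxy-2,6-dimethylocta-2,6-dien-1-yl]-3-methyldihydrofuran-2(3H)-one, via 2-alkoxybenzoxazoline adduct 14 (not isolated)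
Conditions: 4 (1.6 equiv), 5,7-di-tert-butyl-3-phenyl-1,3-benzoxazol-3-ium tetrafluoroborate (1.5 equiv), pyridine, MTBE, rt, 20 min; then 13 (1.0 equiv), [Ir(ppy)2(dtbbpy)]PF6 (1.5 mol %), NiBr2(dtbbpy) (5 mol %), quinuclidine (1.8 equiv), DMA/MTBE, blue LEDs (450 nm), rt
Reagents that add atoms: none
Why: Proposed new method: a nickel/photoredox deoxygenative alkyl–alkenyl coupling in which adduct 14 is oxidised by the excited iridium photocatalyst, loses its C2 proton to quinuclidine and fragments by β-scission (driven by formation of the benzoxazolone) to the primary β-acyloxyalkyl radical, which is captured by the alkenyl–nickel bromide formed by stereoretentive oxidative addition of zerovalent nickel into 13, so that reductive elimination from trivalent nickel forms the lactone CH2–C(sp2) bond with the E geometry kept and without a long-lived alkyl–metal species that could expel the β-carboxylate; the closest known reaction type is the nickel/photoredox deoxygenative arylation of alcohols with aryl halides through such azolium adducts, and what is new is an unactivated trisubstituted alkenyl bromide as partner and a β-acyloxy alcohol as radical source, with both stereocentres untouched.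

Step 8
Reactants: 15 (3R,5S)-5-[(2E,6E)-8-hydroxy-2,6-dimethylocta-2,6-dien-1-yl]-3-methyldihydrofuran-2(3H)-one
Product: 16 (3R,5S)-5-[(2E,6E)-8-bromo-2,6-dimethylocta-2,6-dien-1-yl]-3-methyldihydrofuran-2(3H)-one
Conditions: CBr4, PPh3, CH2Cl2, −20 → 0 °C
Reagents that add atoms: tetrabromomethane, BrC(Br)(Br)Br
Why: Appel reaction, an SN2 displacement of the alkoxyphosphonium by bromide at the primary allylic carbon without allylic transposition and with the lactone inert.

Step 9
Reactants: 17 2,3,4-trimethoxybenzaldehyde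
Product: 21 6-iodo-2,3,4-trimethoxybenzaldehyde, via lithium amino alkoxide 18 (not isolated), via aryllithium 19 (not isolated), via iodo amino alkoxide 20 (not isolated)
Conditions: LiN(Me)CH2CH2NMe2 (from N,N,N′-trimethylethylenediamine and n-BuLi), THF, −20 °C; n-BuLi (3 equiv), −20 °C; iodine, −78 °C → rt; H2O
Reagents that add atoms: iodine, [I][I]
Why: Directed ortho-metalation by the Comins α-amino alkoxide method, in which the chelating amino alkoxide made in situ from the aldehyde directs n-BuLi to the only free ortho position (C6) rather than to the position next to the 4-methoxy group, and iodine quenches the aryllithium.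

Step 10
Reactants: 21 6-iodo-2,3,4-trimethoxybenzaldehyde
Product: 23 2-hydroxy-6-iodo-3,4-dimethoxybenzaldehyde, via aryloxydichloroborane 22 (not isolated)
Conditions: BCl3 (1.2 equiv), CH2Cl2, −78 → 0 °C; H2O
Reagents that add atoms: none
Why: Chelation-controlled Lewis-acid ether cleavage, in which BCl3 bound to the aldehyde oxygen removes only the methyl of the ortho methoxy group through a six-membered chelate.

Step 11
Reactants: 23 2-hydroxy-6-iodo-3,4-dimethoxybenzaldehyde
Product: 25 5-iodo-2,3-dimethoxy-6-methylphenol, via benzyl triethylsilyl ether 24 (not isolated)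
Conditions: Et3SiH (4 equiv), CF3CO2H, CH2Cl2, 0 °C → rt
Reagents that add atoms: none
Why: Ionic hydrogenation, in which hydride transfer to the protonated aldehyde and then to the benzylic cation (stabilised by the ortho-OH and para-OMe groups) turns CHO into CH3 while the aryl iodide stays.

Step 12
Reactants: 25 5-iodo-2,3-dimethoxy-6-methylphenol; 16 (3R,5S)-5-[(2E,6E)-8-bromo-2,6-dimethylocta-2,6-dien-1-yl]-3-methyldihydrofuran-2(3H)-one
Product: 28 antroquinonol Y = (3R,5S)-5-[(2E,6E)-8-(3-hydroxy-4,5-dimethoxy-2-methylphenyl)-2,6-dimethylocta-2,6-dien-1-yl]-3-methyldihydrofuran-2(3H)-one, via dilithio phenoxide 26 (not isolated), via arylcopper 27 (not isolated)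
Conditions: 25 (1.5 equiv), t-BuLi (4.5 equiv), THF, −78 °C; CuBr·SMe2 (1.5 equiv), −78 → −40 °C; 16 (1.0 equiv), −78 → −20 °C; H2O
Reagents that add atoms: none
Why: Copper-mediated allylic substitution after iodine–lithium exchange, in which the arylcopper attacks the primary allylic carbon (SN2, the fully substituted γ-carbon disfavouring SN2′) to form the aryl–CH2 bond with both E alkenes kept, while the soft organocopper leaves the lactone and its two stereocentres alone.

**Compound list**

1 | (5S)-5-[(trityloxy)methyl]dihydrofuran-2(3H)-one | O=C1CC[C@@H](COC(c2ccccc2)(c2ccccc2)c2ccccc2)O1 | starting material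
2 | lithium enolate of 1 (formed in the flask) | [Li]OC1=CC[C@@H](COC(c2ccccc2)(c2ccccc2)c2ccccc2)O1 | intermediate
3 | (3R,5S)-3-methyl-5-[(trityloxy)methyl]dihydrofuran-2(3H)-one (trans) | C(c1ccccc1)(c1ccccc1)(c1ccccc1)OC[C@@H]1C[C@@H](C)C(=O)O1 | intermediate
4 | (3R,5S)-5-(hydroxymethyl)-3-methyldihydrofuran-2(3H)-one | OC[C@@H]1C[C@@H](C)C(=O)O1 | intermediate
5 | geranyl acetate, (2E)-3,7-dimethylocta-2,6-dien-1-yl acetate | CC(C)=CCC/C(C)=C/COC(C)=O | starting material
6 | 5-[(3E)-5-acetoxy-3-methylpent-3-en-1-yl]-3,3-dimethyl-1,2,4-trioxolane (formed in the flask) | CC1(C)OOC(CC/C(C)=C/COC(C)=O)O1 | intermediate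
7 | (2E)-3-methyl-6-oxohex-2-en-1-yl acetate | O=CCC/C(C)=C/COC(C)=O | intermediate
8 | (2E)-3-methylhept-2-en-6-yn-1-ol | C#CCC/C(C)=C/CO | intermediate
9 | dilithium salt of 8, lithium on O and on the alkyne terminus (formed in the flask) | [Li]C#CCC/C(C)=C/CO[Li] | intermediate
10 | (2E)-3-methyloct-2-en-6-yn-1-ol | CC#CCC/C(C)=C/CO | intermediate
11 | (2E,6E)-3-methylocta-2,6-dien-1-ol carrying Cp2ZrCl on O and on C7 (formed in the flask) | C/C(=C\CC/C(C)=C/CO[Zr](Cl)(C1C=CC=C1)C1C=CC=C1)[Zr](Cl)(C1C=CC=C1)C1C=CC=C1 | intermediate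
12 | (2E,6E)-7-bromo-3-methylocta-2,6-dien-1-ol carrying Cp2ZrCl on O (formed in the flask) | C/C(Br)=C\CC/C(C)=C/CO[Zr](Cl)(C1C=CC=C1)C1C=CC=C1 | intermediate
13 | (2E,6E)-7-bromo-3-methylocta-2,6-dien-1-ol | C/C(Br)=C\CC/C(C)=C/CO | intermediate
14 | (3R,5S)-5-{[(5,7-di-tert-butyl-3-phenyl-2,3-dihydro-1,3-benzoxazol-2-yl)oxy]methyl}-3-methyldihydrofuran-2(3H)-one, both epimers at the aminal carbon (formed in the flask) | CC(C)(C)c1cc(C(C)(C)C)c2OC(OC[C@@H]3C[C@@H](C)C(=O)O3)N(c3ccccc3)c2c1 | intermediate
15 | (3R,5S)-5-[(2E,6E)-8-hydroxy-2,6-dimethylocta-2,6-dien-1-yl]-3-methyldihydrofuran-2(3H)-one | OC/C=C(\C)CC/C=C(\C)C[C@@H]1C[C@@H](C)C(=O)O1 | intermediate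
16 | (3R,5S)-5-[(2E,6E)-8-bromo-2,6-dimethylocta-2,6-dien-1-yl]-3-methyldihydrofuran-2(3H)-one | BrC/C=C(\C)CC/C=C(\C)C[C@@H]1C[C@@H](C)C(=O)O1 | intermediate
17 | 2,3,4-trimethoxybenzaldehyde | COc1ccc(C=O)c(OC)c1OC | starting material
18 | lithium α-amino alkoxide from 17 and LiN(Me)CH2CH2NMe2 (formed in the flask) | COc1ccc(C(O[Li])N(C)CCN(C)C)c(OC)c1OC | intermediate
19 | 18 lithiated at C6 of the ring (formed in the flask) | COc1cc([Li])c(C(O[Li])N(C)CCN(C)C)c(OC)c1OC | intermediate
20 | 18 iodinated at C6 of the ring (formed in the flask) | COc1cc(I)c(C(O[Li])N(C)CCN(C)C)c(OC)c1OC | intermediate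
21 | 6-iodo-2,3,4-trimethoxybenzaldehyde | COc1cc(I)c(C=O)c(OC)c1OC | intermediate
22 | 2-formyl-3-iodo-5,6-dimethoxyphenoxy(dichloro)borane (formed in the flask) | COc1cc(I)c(C=O)c(OB(Cl)Cl)c1OC | intermediate
23 | 2-hydroxy-6-iodo-3,4-dimethoxybenzaldehyde | COc1cc(I)c(C=O)c(O)c1OC | intermediate
24 | 3-iodo-5,6-dimethoxy-2-{[(triethylsilyl)oxy]methyl}phenol (formed in the flask) | COc1cc(I)c(CO[Si](CC)(CC)CC)c(O)c1OC | intermediate
25 | 5-iodo-2,3-dimethoxy-6-methylphenol | COc1cc(I)c(C)c(O)c1OC | intermediate
26 | lithium 5-lithio-2,3-dimethoxy-6-methylphenoxide (formed in the flask) | COc1cc([Li])c(C)c(O[Li])c1OC | intermediate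
27 | lithium 5-cuprio-2,3-dimethoxy-6-methylphenoxide, the arylcopper (formed in the flask) | COc1cc([Cu])c(C)c(O[Li])c1OC | intermediate
28 | antroquinonol Y, (3R,5S)-5-[(2E,6E)-8-(3-hydroxy-4,5-dimethoxy-2-methylphenyl)-2,6-dimethylocta-2,6-dien-1-yl]-3-methyldihydrofuran-2(3H)-one | COc1cc(C/C=C(\C)CC/C=C(\C)C[C@@H]2C[C@@H](C)C(=O)O2)c(C)c(O)c1OC | target

**Step count and risks**

Total step count: 12. Longest linear sequence: 7 steps (steps 3, 4, 5, 6, 7, 8 and 12, from geranyl acetate 5).

The three steps most likely to fail: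

Step 7, the proposed new coupling. The hindered alkenyl bromide may add slowly to nickel, the free allylic OH of 13 may be etherified, and the primary radical may simply be reduced. The fallback uses known chemistry and sets out from 4. Iodination (iodine, PPh3, imidazole, CH2Cl2, 0 °C) gives (3R,5S)-5-(iodomethyl)-3-methyldihydrofuran-2(3H)-one F1. A nickel-catalysed reductive cross-electrophile coupling of F1 with alkenyl bromide 13 (NiBr2(dme), 4,4′-di-tert-butyl-2,2′-bipyridine, Mn powder, NaI, DMA, rt) is an established alkyl halide/alkenyl bromide coupling that also runs through the alkyl radical and keeps the alkene geometry. It comes back to the route at 15.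

Step 11, the ionic hydrogenation. The electron-rich benzylic cation may attack a second arene (diarylmethane) or the iodide may be lost in acid. The fallback sets out from 23 and avoids cations. Acylation (ClCO2Et, Et3N, THF, 0 °C) gives 2-formyl-3-iodo-5,6-dimethoxyphenyl ethyl carbonate F2. NaBH4 in THF/H2O (0 °C → rt) then reduces the aldehyde; the alkoxide takes over the carbonate, 1,4-elimination gives an ortho-quinone methide, and this is reduced in situ. It comes back at 25.

Step 12, the final aryl–allyl union. The dianionic aryl metal may be sluggish, some SN2′ or O-allylation may occur, and the allylic bromide 16 is sensitive. The fallback sets out from 25. Miyaura borylation (bis(pinacolato)diboron, Pd(dppf)Cl2, KOAc, dioxane, 80 °C) gives 2,3-dimethoxy-6-methyl-5-(4,4,5,5-tetramethyl-1,3,2-dioxaborolan-2-yl)phenol F3. A Suzuki–Miyaura allyl–aryl coupling of F3 with 16 (Pd(PPh3)4, K2CO3, THF/H2O, 50 °C) gives the linear product with the lactone intact. It comes back at the target 28.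

**Further compounds**

F1 | step 7 | (3R,5S)-5-(iodomethyl)-3-methyldihydrofuran-2(3H)-one | IC[C@@H]1C[C@@H](C)C(=O)O1
F2 | step 11 | 2-formyl-3-iodo-5,6-dimethoxyphenyl ethyl carbonate | CCOC(=O)Oc1c(C=O)c(I)cc(OC)c1OC
F3 | step 12 | 2,3-dimethoxy-6-methyl-5-(4,4,5,5-tetramethyl-1,3,2-dioxaborolan-2-yl)phenol | COc1cc(B2OC(C)(C)C(C)(C)O2)c(C)c(O)c1OC
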